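## Retrosynthetic overview
1. The target comes from its 4'-O-acetate by a neutral enzymatic deacetylation, so no base ever touches the flavanone.
2. Rings C and A are both made in one flask from an acyclic (S)-δ-hydroxy-β-diketone. Cyclodehydration closes ring C (O1–C8a). A [3+3] double C-acylation (C8–C7 and C4a–C5) with a prenylmalonyl C3 unit then builds ring A.
3. O1 sits on C8a before ring A exists and the C3 unit is symmetric. Prenyl can therefore only end up para to O1, at C6, and no 6-/8-prenyl problem arises.
4. C2 (S) is set by a catalytic enantioselective vinylogous Mukaiyama aldol of vanillin acetate with the bis(silyl) dienol ether of acetylacetone. The C2–O bond is never broken afterwards.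
5. Ring order: B (bought), then C, then A.

Assumption: (S)-BINOL/Ti(OiPr)4 is taken to deliver the nucleophile to the Si face of the aromatic aldehyde, as in related BINOL–titanium additions. The configuration of the aldol is checked by Mosher esters, and (R)-BINOL would be used if the sense proved opposite.

## Route

Step 1
Reactants: 1 acetylacetone (pentane-2,4-dione)
Product: 2 2,4-bis(trimethylsilyloxy)penta-1,3-diene
Conditions: Me3SiOTf (2.2 equiv), Et3N (2.5 equiv), Et2O, 0 °C → rt
Reagents that add atoms: trimethylsilyl trifluoromethanesulfonate, C[Si](C)(C)OS(=O)(=O)C(F)(F)F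
Why: Double soft enolisation and O-silylation of the β-diketone gives a Chan-type 1,3-bis(silyloxy)diene, a neutral equivalent of the acetylacetone dianion, and no stereocentre is formed.

Step 2
Reactants: 2 2,4-bis(trimethylsilyloxy)penta-1,3-diene; 3 vanillin acetate (4-formyl-2-methoxyphenyl acetate)
Product: 5 4-[(1S)-1-hydroxy-3,5-dioxohexyl]-2-methoxyphenyl acetate, via bis-silylated aldol adduct 4 (not isolated)
Conditions: (S)-BINOL (10 mol %), Ti(OiPr)4 (10 mol %), 4 Å MS, THF, −78 → −20 °C; then 10% aq. citric acid, THF, 0 °C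
Reagents that add atoms: none
Why: In this catalytic enantioselective vinylogous Mukaiyama aldol reaction, the terminal CH2 of 2 (its most nucleophilic site) adds to the Si face of aldehyde 3 held by the (S)-BINOL–Ti(OiPr)4 complex, which sets the carbinol (future C2) as S, and the mild acidic work-up removes both silyl groups without cyclising or dehydrating the aldol.

Step 3
Reactants: 6 diethyl malonate; 7 prenyl bromide (1-bromo-3-methylbut-2-ene)
Product: 9 2-(3-methylbut-2-en-1-yl)malonic acid, via diethyl prenylmalonate 8 (not isolated)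
Conditions: NaOEt, EtOH, 0 °C → rt; then KOH, H2O/EtOH, rt; cold 2 M HCl to pH 2
Reagents that add atoms: potassium hydroxide, [OH-].[K+]
Why: Malonic ester alkylation (SN2 at the primary allylic bromide) is followed by saponification in the same pot, and cold acidification avoids decarboxylation and lactonisation onto the alkene.

Step 4
Reactants: 5 4-[(1S)-1-hydroxy-3,5-dioxohexyl]-2-methoxyphenyl acetate; 9 2-(3-methylbut-2-en-1-yl)malonic acid
Product: 12 (2S)-4'-O-acetyl derivative of the target, via dihydropyranone 10 (not isolated), via prenylmalonyl dichloride 11 (not isolated)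
Conditions: 5, (+)-camphor-10-sulfonic acid (5 mol %), 4 Å MS, CH2Cl2, rt, 2 h; then −20 °C, slow addition of 11 (1.2 equiv, made beforehand from 9 and Me2C=C(Cl)NMe2, 2.4 equiv, CH2Cl2, 0 °C), Et2O co-solvent, −20 °C → rt, 24 h, slow argon purge; pH 7 phosphate buffer
Reagents that add atoms: none
Why: Proposed new method: acid first closes ring C by 6-exo hemiketalisation of the C2 hydroxyl on the distal carbonyl and loss of water (the C2–O bond is untouched, so S is retained); the protonated or O-acylated dihydropyranone 10 then loses a proton from its 6-methyl group to give a 2-alkoxydienol whose terminal carbon (C8) and then C4a are C-acylated by the two acyl chloride (chlorocarbonylketene) ends of 11, O-acylations being reversible under HCl while the C,C-closure is made irreversible by tautomerisation to the phloroglucinol ring; the closest known reaction type is the Effenberger [3+3] annulation of enol ethers with malonyl dichloride (which tolerates prenyl groups), and because O1 already sits on C8a and the C3 unit is symmetric the prenyl group can only end up at C6, while the base-free medium excludes retro-oxa-Michael racemisation.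

Step 5
Reactants: 12 (2S)-4'-O-acetyl derivative of the target
Product: 13 target
Conditions: immobilised Candida antarctica lipase B (Novozym 435), n-BuOH (5 equiv), MTBE, 40 °C
Reagents that add atoms: none
Why: Lipase-catalysed transesterification to butanol cleaves the exposed phenolic acetate at neutral pH, so ring C cannot open by retro-oxa-Michael reaction (no racemisation at C2, no 6-/8-prenyl scrambling) and the prenyl group cannot cyclise under acid.

## Compound list
1 | acetylacetone (pentane-2,4-dione) | CC(=O)CC(C)=O | starting material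
2 | 2,4-bis(trimethylsilyloxy)penta-1,3-diene (E/Z mixture at C3=C4, geometry lost later) | C=C(O[Si](C)(C)C)C=C(C)O[Si](C)(C)C | intermediate
3 | vanillin acetate (4-formyl-2-methoxyphenyl acetate) | COc1cc(C=O)ccc1OC(C)=O | starting material
4 | 4-[(1S)-3-oxo-1,5-bis(trimethylsilyloxy)hex-4-en-1-yl]-2-methoxyphenyl acetate (not isolated, E/Z mixture) | COc1cc([C@@H](O[Si](C)(C)C)CC(=O)C=C(C)O[Si](C)(C)C)ccc1OC(C)=O | intermediate
5 | 4-[(1S)-1-hydroxy-3,5-dioxohexyl]-2-methoxyphenyl acetate | COc1cc([C@@H](O)CC(=O)CC(C)=O)ccc1OC(C)=O | intermediate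
6 | diethyl malonate | CCOC(=O)CC(=O)OCC | starting material
7 | prenyl bromide (1-bromo-3-methylbut-2-ene) | CC(C)=CCBr | starting material
8 | diethyl 2-(3-methylbut-2-en-1-yl)malonate (not isolated) | CCOC(=O)C(CC=C(C)C)C(=O)OCC | intermediate
9 | 2-(3-methylbut-2-en-1-yl)malonic acid | OC(=O)C(CC=C(C)C)C(O)=O | intermediate
10 | 4-[(2S)-6-methyl-4-oxo-3,4-dihydro-2H-pyran-2-yl]-2-methoxyphenyl acetate (not isolated) | COc1cc([C@@H]2CC(=O)C=C(C)O2)ccc1OC(C)=O | intermediate
11 | 2-(3-methylbut-2-en-1-yl)malonyl dichloride (not isolated) | CC(C)=CCC(C(Cl)=O)C(Cl)=O | intermediate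
12 | 4-[(2S)-5,7-dihydroxy-6-(3-methylbut-2-en-1-yl)-4-oxo-3,4-dihydro-2H-chromen-2-yl]-2-methoxyphenyl acetate | COc1cc([C@@H]2CC(=O)c3c(cc(O)c(CC=C(C)C)c3O)O2)ccc1OC(C)=O | intermediate
13 | (2S)-5,7-dihydroxy-2-(4-hydroxy-3-methoxyphenyl)-6-(3-methylbut-2-en-1-yl)-2,3-dihydro-4H-chromen-4-one | COc1cc([C@@H]2CC(=O)c3c(cc(O)c(CC=C(C)C)c3O)O2)ccc1O | target

## Step count and risks
Total steps: 5. Longest linear sequence: 4 (1 → 2 → 5 → 12 → 13).

**Step 4 (highest risk).** There are three ways it could fail.
- The vinylogous ester 10 may be too poor a nucleophile.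
- The C4 carbonyl oxygen may join in an O,C-annulation and give a fused 2-pyranone.
- HCl may cyclise the new prenyl-phloroglucinol to a chroman.

The fallback sets out from 3 and 7 and comes back at 12. It drops the de novo ring A and applies the same symmetry argument to an aromatic block. Aldehyde 3 undergoes a Ti(OiPr)4/(R)-BINOL Mukaiyama acetate aldol with 1-(tert-butylthio)-1-(trimethylsilyloxy)ethene. This gives the O-silylated (R)-aldol thioester F1 and, after dilute acid, the (R)-β-hydroxy thioester F2. Phloroglucinol is C-prenylated with 7 (aq. KOH, 0 °C) to 2-prenylphloroglucinol F3. A Mitsunobu etherification (PPh3, DIAD, THF, 0 °C) joins F2 to the one unhindered hydroxyl of F3, the one para to prenyl. It proceeds with inversion and gives the (S)-aryl ether thioester F4. AgO2CCF3/Na2HPO4 in CH2Cl2 then activates the thioester for an intramolecular Friedel–Crafts acylation. The two positions ortho to the ether oxygen are equivalent, so only 12 can form.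

**Step 2.** The diketone-derived diene is less studied than ester-derived ones. The ee may be moderate, or the adduct may cyclise during work-up. The fallback sets out from 2 and 3 and comes back at 5. It makes the aldol racemic and resolves it. BF3·OEt2 (CH2Cl2, −78 °C) and the same citric acid work-up give the racemic aldol F5. Novozym 435 and vinyl acetate in MTBE acetylate the R enantiomer (Kazlauskas preference for aryl carbinols) to the (R)-carbinol acetate F6. Unreacted (S)-5 is separated by chromatography at about 50% conversion.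

**Step 5.** The lipase may not accept the hindered guaiacyl acetate. Any basic substitute would open ring C, which would racemise C2 and scramble 6-/8-prenyl. The fallback sets out from 2 and comes back at 13. It changes the phenol protecting group to a silyl ether that is removed by fluoride. Vanillin is silylated (TBSCl, imidazole, DMF) to O-TBS-vanillin F7. The aldol of step 2 run on F7 gives the silylated adduct F8 and then the (S)-aldol F9. The one-flask ring closure of step 4 run on F9 and 9 gives, through the dihydropyranone F10, the 4'-O-TBS flavanone F11. Et3N·3HF in THF at 0 °C (a slightly acidic fluoride source) then frees 13.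

## Further compounds
F1 | step 4 | S-tert-butyl (3R)-3-(4-acetoxy-3-methoxyphenyl)-3-(trimethylsilyloxy)propanethioate | COc1cc([C@H](O[Si](C)(C)C)CC(=O)SC(C)(C)C)ccc1OC(C)=O
F2 | step 4 | S-tert-butyl (3R)-3-(4-acetoxy-3-methoxyphenyl)-3-hydroxypropanethioate | COc1cc([C@H](O)CC(=O)SC(C)(C)C)ccc1OC(C)=O
F3 | step 4 | 2-(3-methylbut-2-en-1-yl)benzene-1,3,5-triol | CC(C)=CCc1c(O)cc(O)cc1O
F4 | step 4 | S-tert-butyl (3S)-3-(4-acetoxy-3-methoxyphenyl)-3-[3,5-dihydroxy-4-(3-methylbut-2-en-1-yl)phenoxy]propanethioate | COc1cc([C@@H](Oc2cc(O)c(CC=C(C)C)c(O)c2)CC(=O)SC(C)(C)C)ccc1OC(C)=O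
F5 | step 2 | racemic 4-(1-hydroxy-3,5-dioxohexyl)-2-methoxyphenyl acetate | COc1cc(C(O)CC(=O)CC(C)=O)ccc1OC(C)=O
F6 | step 2 | 4-[(1R)-1-acetoxy-3,5-dioxohexyl]-2-methoxyphenyl acetate | COc1cc([C@H](OC(C)=O)CC(=O)CC(C)=O)ccc1OC(C)=O
F7 | step 5 | 4-(tert-butyldimethylsilyloxy)-3-methoxybenzaldehyde | COc1cc(C=O)ccc1O[Si](C)(C)C(C)(C)C
F8 | step 5 | (6S)-6-[4-(tert-butyldimethylsilyloxy)-3-methoxyphenyl]-2,6-bis(trimethylsilyloxy)hex-2-en-4-one | COc1cc([C@@H](O[Si](C)(C)C)CC(=O)C=C(C)O[Si](C)(C)C)ccc1O[Si](C)(C)C(C)(C)C
F9 | step 5 | (6S)-6-[4-(tert-butyldimethylsilyloxy)-3-methoxyphenyl]-6-hydroxyhexane-2,4-dione | COc1cc([C@@H](O)CC(=O)CC(C)=O)ccc1O[Si](C)(C)C(C)(C)C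
F10 | step 5 | (2S)-2-[4-(tert-butyldimethylsilyloxy)-3-methoxyphenyl]-6-methyl-2,3-dihydro-4H-pyran-4-one | COc1cc([C@@H]2CC(=O)C=C(C)O2)ccc1O[Si](C)(C)C(C)(C)C
F11 | step 5 | (2S)-2-[4-(tert-butyldimethylsilyloxy)-3-methoxyphenyl]-5,7-dihydroxy-6-(3-methylbut-2-en-1-yl)-2,3-dihydro-4H-chromen-4-one | COc1cc([C@@H]2CC(=O)c3c(cc(O)c(CC=C(C)C)c3O)O2)ccc1O[Si](C)(C)C(C)(C)C
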